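**Numbering.** Briarane numbering is used throughout: ring A = C1, C10–C14; ring C = the temporary six-membered ring C4–C9; compounds are numbered 1–50 in order of first appearance in the steps.

## Analysis of the target

The target is a briarane: a ten-membered carbocycle (C1–C10) trans-fused across C1–C10 to cyclohexanone ring A and cis-fused across C7–C8 to a γ-lactone (C7, C8, C17, C19, O). It has ten stereocentres (C1, C2, C6, C7, C8, C9, C10, C11, C14, C17) and a Z C3=C4 alkene conjugated with the exocyclic C5=C16 methylene. The C1 methyl is anti to H10 and syn to the C11 methyl, the C14 butyrate is trans to the C1 methyl, and the lactone carries the C8 hydroxyl and the C17 methyl together on its convex face. Sensitive points are the C14 butyrate β to the C12 ketone (elimination), the enolisable C11 in its more crowded orientation, the secondary allylic C6 chloride next to a 1,3-diene, and three different acyl groups beside a free tertiary alcohol. The difficulty is a medium ring that contains a fully substituted carbon (C1) between oxygenated C2 and C10, contiguous stereocentres from C6 round to C2, and oxidation states at C5, C6, C9, C12 and C14 that must be told apart late. The strategy rests on one feature: the C1–C2 bond, the Z C3=C4 alkene and the C9 oxygen form the retron of an oxy-Cope rearrangement across a C4–C9 bond that the target lacks, that is, of a six-membered ring C (C4–C9) bearing ring A at C9 and an alkoxyvinyl group at C4.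

## Retrosynthetic reasoning

**C12, C5, C6 (50 ⇒ 49 ⇒ 48 ⇒ 47 ⇒ 45).** The C12 ketone is unveiled last from silyl ether 48 via alcohol 49, so the β-acyloxy ketone exists only in the final compound. The C5 methylene comes from ketone 47, and the chloride from α-hydroxy ketone 45 by SN2 inversion. The cut is made at the α-keto stage because displacement there is fast and cannot go SN2′, as it could on the allylic alcohol.

**Acyl pattern and lactone (45 ⇒ 44 ⇒ 42 ⇒ 40 ⇒ 37).** The lactone is masked as a cyclic lactol acetal so that no electrophilic carbonyl sits beside the C9 alkoxide in the key step; it is regenerated in 44. C14 is carried as a triethylsilyl ether in its final configuration, C12 as a tert-butyldimethylsilyl ether, and O6/O8 as one silylene, so each hydroxyl can be freed alone. The C9 alcohol comes from ketone 37 by hydride addition under Felkin–Anh control from C10.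

**Key disconnection (37 ⇒ 34).** Reconnecting C4–C9 and cutting C1–C2 turns the ten-membered ketone 37 into the cis-dialkenyl cyclohexanol 34. The gain is the medium ring without any macrocyclisation, the quaternary C1 and C2 by chirality transfer, and the Z alkene. The forward step needs the ring A alkene and the (E)-enol ether cis on ring C and a chair with C4–C5 axial; the O6/O8 silylene bridge in 34 is there to enforce that chair.

**C4 side chain and C9 carbinol (34 ⇒ 29 ⇒ 28 ⇒ 27 ⇒ 26).** In 34, ring A, the C4 substituent and C17 all stand on one face of ring C. Adding a ring A nucleophile to a C9 ketone would have to enter syn to both neighbours, so that bond is not made this way. Instead the C9–O bond is made syn to the C8 hydroxyl by directed epoxidation of diene 26 (giving 27), and the C4–C3 bond anti to it by SN2 opening with an acetylide (28). The (E)-enol ether then follows from the terminal alkyne 29 by syn borylation and copper etherification. Every relationship is fixed by mechanism, not by facial bias.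

**C9–C10 (26 ⇒ 12 + 23).** The two rings are joined by alkenyl–alkenyl cross-coupling of ring A bromide 12 with enol triflate 23. No stereocentre is formed, and 23 is a single regioisomer because C8 is quaternary.

**Ring C (23 ⇒ 22 ⇒ 20 ⇒ 19).** The C4–C9 bond of ring C is the bond made by Ferrier carbocyclisation of hexenopyranoside 19. This gives the 1,3-related C5 ketone and C9 carbinol of 20 directly and takes C6, C7 and C8 from the sugar.

**C8–C17 (17 ⇒ 15 ⇒ 13).** The quaternary C8 and C17 come from an intramolecular Reformatsky reaction of the O7-bound 2-bromopropanoate in 15 onto the C8 ketone. The tether forces cis fusion, so the C8 hydroxyl and C17 are set relative to C7 on a rigid pyranoside made from mannoside 13.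

**Ring A (12 ⇒ 8 ⇒ 6 ⇒ 4 ⇒ 1).** (R)-Carvone 1 supplies C12; C11 is set by trans alkylation (2) and C14 by Luche reduction of 8. The bromine is placed on C10 by raising the enone to dione 4 and transposing through vinylogous ester 5 to bromo enone 6.

## Alternatives that were turned down

**Alternative 1: late Reformatsky lactone annulation.** The C8–C17 bond is cut last. In the forward step the C7 2-bromopropanoate A2, which holds the finished ten-membered ring with a C8 ketone, is reduced to a samarium enolate that adds to C8 and gives the hydroxy lactone A1.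
- For it: the lactone, C8 and C17 are made in one step, cis fusion is enforced by the tether, and no carboxyl masking is needed. On lactone step economy it is stronger than the chosen route, which spends four steps masking and unmasking C19.
- Against it: A2 carries an α-silyloxy and an α-acyloxy ketone, an allylic chloride and a β-acyloxy ketone, all of which a one-electron reductant can cleave. The route also says nothing about how the ten-membered ring, C1 and the Z alkene are made, so the hardest problem is only postponed.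
- Comparison: the chosen strategy uses the same bond construction early (step 13), on a pyranoside where none of these groups exists, and offers in its place a ring-forming step that also sets C1 and C2.

**Alternative 2: ozonolytic unveiling of an octalin.** The transannular C2–C7 bond is cut. Ozonolysis of the tetrasubstituted ring-fusion alkene of octalin A4 would give the ten-membered 2,7-dione A3.
- For it: cleavage of such an alkene is about as reliable as a ring-forming step can be. The stereocentres at C1, C8, C9 and C10 are set on a rigid decalin and a chiral-pool terpenoid supplies the carbon. On certainty of ring formation it is stronger than the oxy-Cope.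
- Against it: A3 arrives with C2 and C7 as ketones and C3–C4 saturated. Two carbonyls then have to be reduced with control on the flexible ring, and the Z alkene has to be introduced regioselectively between them. The C6 chloride sits α to the new C7 ketone, where it can epimerise or eliminate.
- Comparison: the chosen strategy delivers C2 with its oxygen, the Z alkene and C1 in the ring-forming event itself, at the price of a less certain key step.

**Alternative 3: [2,3]-Wittig ring contraction.** The C9–C10 bond is cut. The C9 enolate of the 13-membered α-allyloxy ketone A6 would rearrange across ring A to the ten-membered hydroxy ketone A5.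
- For it: it is also a sigmatropic route, it sets C9 and C10 together, leaves a C11=C12 alkene as a handle, and tolerates the diene and chloride being in place. It is equal to the chosen route in avoiding a direct ten-membered closure.
- Against it: A6 must first be made by closing a 13-membered ether, which is an end-to-end cyclisation. The C8 ketone can also enolise toward C7, where loss of the β-chloride at C6 would destroy the substrate. Stereocontrol at C9 and C10 through a macrocyclic transition state is hard to predict. A5 still lacks C17–C19 and the C11/C12 functionality, so an Alternative-1-type addition would be needed afterwards.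
- Comparison: the oxy-Cope makes the ring itself, with the lactone carbons already attached, whereas this rearrangement makes one bond of a ring that has to be closed beforehand.

Key step: step 29

Remark on the chemistry: centres that are destroyed or equilibrated later (the CHBr carbon of 14–16, the enolised C1 of 4, the C9 carbinol of 20 and 21, the acetal carbon C19 of 31–43) are carried as mixtures; where the SMILES fixes one, it shows the expected major isomer.

Remark on the chemistry: the SMILES of the Tebbe reagent Cp2Ti(μ-Cl)(μ-CH2)AlMe2 in step 39 shows the Ti–CH2–Al linkage with the chloride bound to titanium only; the dative Cl→Al bridge and the η5 bonding of the cyclopentadienyl rings are not drawn.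

## Route

Step 1
Reactants: 1 (R)-carvone
Product: 2 (5R,6S)-2,6-dimethyl-5-(prop-1-en-2-yl)cyclohex-2-en-1-one
Conditions: LiN(i-Pr)2, THF, −78 °C; MeI, −78 → 0 °C
Reagents that add atoms: iodomethane CI
Why: Kinetic α′-enolate alkylation; the electrophile enters anti to the adjacent isopropenyl group, which sets C11 relative to the carvone stereocentre (future C12).

Step 2
Reactants: 2 (5R,6S)-2,6-dimethyl-5-(prop-1-en-2-yl)cyclohex-2-en-1-one
Product: 3 2,3-epoxy ketone of 2 (oxirane trans to the isopropenyl group)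
Conditions: H2O2 (30%), NaOH (cat.), MeOH, 0 °C
Reagents that add atoms: hydrogen peroxide OO
Why: Nucleophilic epoxidation touches only the enone alkene and leaves the isopropenyl group; the oxirane configuration is lost in step 3.

Step 3
Reactants: 3 2,3-epoxy ketone
Product: 4 (4S,5R)-2,4-dimethyl-5-(prop-1-en-2-yl)cyclohexane-1,3-dione
Conditions: Pd(PPh3)4 (cat.), 1,2-bis(diphenylphosphino)ethane (cat.), toluene, 100 °C
Reagents that add atoms: none
Why: Isomerisation of an α,β-epoxy ketone to a β-diketone under zerovalent palladium catalysis (opening at the α C–O bond, then β-hydride elimination); this brings the future C14 to carbonyl level without touching C11 or C12.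

Step 4
Reactants: 4 (4S,5R)-2,4-dimethyl-5-(prop-1-en-2-yl)cyclohexane-1,3-dione
Product: 5 (5R,6S)-3-methoxy-2,6-dimethyl-5-(prop-1-en-2-yl)cyclohex-2-en-1-one
Conditions: MeOH, HC(OMe)3, TsOH·H2O (cat.), rt → 50 °C
Reagents that add atoms: methanol CO
Why: Acid-catalysed enol etherification under equilibrium control; the methoxy group should settle on the carbonyl remote from the C11 methyl, where it avoids allylic strain, leaving the C10 carbonyl free.

Step 5
Reactants: 5 vinylogous methyl ester
Product: 6 (4S,5R)-3-bromo-2,4-dimethyl-5-(prop-1-en-2-yl)cyclohex-2-en-1-one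
Conditions: (COBr)2, DMF (cat.), CH2Cl2, 0 °C → rt
Reagents that add atoms: oxalyl bromide O=C(Br)C(=O)Br
Why: Vilsmeier-type activation of the vinylogous ester carbonyl, bromide addition at that carbon and loss of bromomethane give the β-bromo enone with 1,3-carbonyl transposition, so bromine lands on C10 next to the C11 methyl.

Step 6
Reactants: 6 bromo enone
Product: 8 (4S,5R)-5-acetoxy-3-bromo-2,4-dimethylcyclohex-2-en-1-one, via methoxy hydroperoxide 7 (not isolated)
Conditions: O3, MeOH/CH2Cl2, −78 °C; then Ac2O, Et3N, DMAP (cat.), 0 °C → rt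
Reagents that add atoms: ozone [O-][O+]=O
Why: Ozone attacks only the electron-rich isopropenyl alkene, the bromo enone being deactivated; acylation of the α-methoxy hydroperoxide triggers a Criegee rearrangement in which the ring carbon migrates to oxygen with retention at C12.

Step 7
Reactants: 8 acetoxy bromo enone
Product: 9 (1S,4S,5R)-5-acetoxy-3-bromo-2,4-dimethylcyclohex-2-en-1-ol
Conditions: NaBH4, CeCl3·7H2O, MeOH, −78 → −20 °C
Reagents that add atoms: none
Why: Luche 1,2-reduction; axial hydride addition to the half-chair with both ring substituents equatorial gives the alcohol cis to the C12 acetate, as in the carvone to cis-carveol case, and this is the C14 configuration of the target.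

Step 8
Reactants: 9 allylic alcohol
Product: 10 C14 triethylsilyl ether of 9
Conditions: Et3SiCl, imidazole, DMF, 0 °C
Reagents that add atoms: chlorotriethylsilane CC[Si](Cl)(CC)CC
Why: Standard silylation; the labile silyl group is put on C14 so that this oxygen can later be freed before the C12 oxygen.

Step 9
Reactants: 10 acetate
Product: 11 C12 alcohol with C14 triethylsilyl ether
Conditions: i-Bu2AlH, CH2Cl2, −78 °C
Reagents that add atoms: none
Why: Reductive removal of the acetate avoids base and leaves the vinyl bromide and the triethylsilyl ether untouched.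

Step 10
Reactants: 11 C12 alcohol
Product: 12 ring A bromide (1S,4S,5R)-3-bromo-5-(tert-butyldimethylsilyloxy)-2,4-dimethyl-1-(triethylsilyloxy)cyclohex-2-ene
Conditions: t-BuMe2SiCl, imidazole, DMF, rt
Reagents that add atoms: tert-butylchlorodimethylsilane CC(C)(C)[Si](C)(C)Cl
Why: Standard silylation; the two silyl ethers differ enough in lability to be removed one after the other in the endgame.

Step 11
Reactants: 13 methyl 4,6-O-benzylidene-α-D-mannopyranoside
Product: 14 methyl 4,6-O-benzylidene-3-O-(2-bromopropanoyl)-α-D-mannopyranoside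
Conditions: CH3CHBrCOCl, Me2SnCl2 (cat.), K2CO3, THF, 0 °C → rt
Reagents that add atoms: 2-bromopropanoyl chloride CC(Br)C(Cl)=O
Why: Tin-catalysed acylation of a cis-1,2-diol goes to the equatorial 3-hydroxyl, which places the propanoate on the oxygen that becomes O7.

Step 12
Reactants: 14 3-O-(2-bromopropanoyl) mannoside
Product: 15 methyl 4,6-O-benzylidene-3-O-(2-bromopropanoyl)-α-D-arabino-hexopyranosid-2-ulose
Conditions: Dess–Martin periodinane, CH2Cl2, rt
Reagents that add atoms: none
Why: Mild oxidation of the remaining axial hydroxyl gives the C8 ketone without acyl migration or epimerisation at C7.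

Step 13
Reactants: 15 2-ulose
Product: 17 cis-fused hydroxy γ-lactone on the gluco-configured pyranoside, via samarium enolate 16 (not isolated)
Conditions: SmI2 (2.2 equiv), THF, −78 °C; aq. NH4Cl
Reagents that add atoms: none
Why: Intramolecular samarium Reformatsky reaction: the C–Br bond is reduced faster than the ketone and the enolate adds through a five-membered transition state. The tether forces cis fusion, so the tertiary hydroxyl takes the gluco (C8) configuration; the C17 methyl takes the convex face, which is also its thermodynamic position, so any epimer can be corrected with DBU.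

Step 14
Reactants: 17 benzylidene lactone
Product: 18 methyl 4-O-benzoyl-6-bromo-6-deoxy analogue of 17
Conditions: N-bromosuccinimide, BaCO3, CCl4, reflux
Reagents that add atoms: N-bromosuccinimide BrN1C(=O)CCC1=O
Why: Hanessian–Hullar opening of the benzylidene acetal gives the O6 benzoate (sugar O4) and the primary bromide in one step; the tertiary alcohol and the lactone are inert.

Step 15
Reactants: 18 6-bromide
Product: 19 methyl 4-O-benzoyl-6-deoxy-hex-5-enopyranoside analogue of 17
Conditions: AgF, pyridine, rt, dark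
Reagents that add atoms: none
Why: Silver-assisted dehydrobromination is the standard entry to hex-5-enopyranosides and spares the benzoate and lactone.

Step 16
Reactants: 19 hex-5-enopyranoside
Product: 20 ring C cyclohexanone (C5 ketone, C6 benzoate, C7–C8 fused lactone with C8 hydroxyl, C9 carbinol)
Conditions: Hg(OCOCF3)2 (cat.), acetone/H2O (2:1), rt
Reagents that add atoms: water O
Why: Ferrier carbocyclisation: oxymercuration of the enol ether, loss of methanol and intramolecular aldol closure form C4–C9 and deliver the C5 ketone and C9 carbinol; C6, C7 and C8 are untouched and the C9 configuration is irrelevant.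

Step 17
Reactants: 20 ring C cyclohexanone
Product: 21 C5 ethylene ketal of 20
Conditions: HOCH2CH2OH, HC(OEt)3, TsOH·H2O (cat.), CH2Cl2, rt
Reagents that add atoms: ethylene glycol OCCO
Why: Ketalisation at room temperature with a water scavenger masks C5 before C9 becomes a ketone and keeps the β-hydroxy ketone from dehydrating.

Step 18
Reactants: 21 C5 ketal
Product: 22 C9 ketone
Conditions: Dess–Martin periodinane, NaHCO3, CH2Cl2, rt
Reagents that add atoms: none
Why: Oxidation of the only secondary alcohol; the tertiary C8 hydroxyl cannot react.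

Step 19
Reactants: 22 C9 ketone
Product: 23 C9 enol triflate (C4=C9)
Conditions: KN(SiMe3)2 (2.2 equiv), THF, −78 °C; PhNTf2, −78 → −20 °C
Reagents that add atoms: N-phenylbis(trifluoromethanesulfonimide) O=S(=O)(N(c1ccccc1)S(=O)(=O)C(F)(F)F)C(F)(F)F
Why: C8 is quaternary, so the ketone can enolise only toward C4 and a single enol triflate results; the second equivalent of base holds the C8 hydroxyl as its alkoxide, which the triflimide does not sulfonylate.

Step 20
Reactants: 12 ring A bromide; 23 enol triflate
Product: 26 diene with ring A on C9 (C10=C1 and C9=C4), via vinyllithium 24 (not isolated), via vinylzinc chloride 25 (not isolated)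
Conditions: 12, t-BuLi (2.1 equiv), THF, −78 °C; ZnCl2, −78 → 0 °C; then 23, Pd2(dba)3 (cat.), SPhos (cat.), THF, 45 °C
Reagents that add atoms: none
Why: Negishi alkenyl–alkenyl coupling; the organozinc tolerates the lactone and benzoate, no stereocentre is formed, and a bulky biaryl phosphine is chosen for the hindered pair.

Step 21
Reactants: 26 diene
Product: 27 4,9-epoxide syn to the C8 hydroxyl
Conditions: VO(acac)2 (cat.), t-BuOOH, CH2Cl2, 0 °C → rt
Reagents that add atoms: tert-butyl hydroperoxide CC(C)(C)OO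
Why: Hydroxyl-directed epoxidation: the vanadium alkoxide of the tertiary C8 alcohol delivers oxygen to the allylic C9=C4 bond on its own face, which sets the C9–O bond syn to O8; the ring A alkene is only homoallylic and is left.

Step 22
Reactants: 27 epoxide
Product: 28 C4 (trimethylsilyl)ethynyl carbinol (alkyne trans to the C9 hydroxyl)
Conditions: Me3SiC≡CH, n-BuLi, toluene, −78 °C; Et2AlCl, 0 °C; then 27, 0 °C → rt
Reagents that add atoms: ethynyltrimethylsilane C#C[Si](C)(C)C
Why: Alkynylalane opening of a 2,3-epoxy alcohol at the carbon remote from the carbinol (C4); SN2 inversion puts the alkyne anti to the C9 oxygen and therefore cis to ring A.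

Step 23
Reactants: 28 silylalkyne benzoate
Product: 29 terminal alkyne with free C6, C8 and C9 hydroxyls
Conditions: K2CO3, MeOH, rt
Reagents that add atoms: none
Why: Methanolysis removes the alkynylsilane and the benzoate together; the γ-lactone recloses on work-up and C17 stays in its thermodynamic configuration.

Step 24
Reactants: 29 triol
Product: 30 O6,O8-di-tert-butylsilylene
Conditions: t-Bu2Si(OTf)2, 2,6-lutidine, CH2Cl2, 0 °C → rt
Reagents that add atoms: di-tert-butylsilyl bis(trifluoromethanesulfonate) CC(C)(C)[Si](OS(=O)(=O)C(F)(F)F)(OS(=O)(=O)C(F)(F)F)C(C)(C)C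
Why: The reagent enters at the only secondary hydroxyl (O6) and closes a six-membered ring onto the cis-1,3 tertiary O8, the C9 hydroxyl being too hindered; the bridge holds O6 and O8 axial and so fixes the chair of ring C needed in step 29.

Step 25
Reactants: 30 silylene lactone
Product: 31 lactol
Conditions: i-Bu2AlH, CH2Cl2, −78 °C
Reagents that add atoms: none
Why: Half-reduction of the γ-lactone at low temperature removes the electrophilic carbonyl that the C9 alkoxide could attack.

Step 26
Reactants: 31 lactol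
Product: 32 lactol tert-butyldimethylsilyl acetal
Conditions: t-BuMe2SiCl, imidazole, DMF, rt
Reagents that add atoms: tert-butylchlorodimethylsilane CC(C)(C)[Si](C)(C)Cl
Why: Only the hemiacetal hydroxyl is accessible; the acetal is stable to base and keeps C19 at the lactone-precursor level.

Step 27
Reactants: 32 terminal alkyne
Product: 33 (E)-alkenyl pinacol boronate
Conditions: B2pin2, CuCl (cat.), NaOt-Bu (cat.), Xantphos (cat.), MeOH, THF, rt
Reagents that add atoms: bis(pinacolato)diboron CC1(C)OB(OC1(C)C)B1OC(C)(C)C(C)(C)O1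
Why: Copper-catalysed syn borylcupration and protonation of a terminal alkyne puts boron on the terminal carbon and gives the E alkene; the free tertiary alcohol is tolerated.

Step 28
Reactants: 33 alkenyl boronate
Product: 34 oxy-Cope precursor (cis-dialkenyl C9 carbinol with (E)-2-(4-methoxybenzyloxy)vinyl group at C4)
Conditions: 4-MeOC6H4CH2OH (excess), Cu(OAc)2, Et3N, 4 Å MS, CH2Cl2, rt, air
Reagents that add atoms: 4-methoxybenzyl alcohol COc1ccc(CO)cc1
Why: Chan–Lam-type C–O coupling of an alkenyl boronate with an alcohol proceeds with retention of alkene geometry and gives the (E)-enol ether; excess benzylic alcohol outcompetes the hindered C9 hydroxyl.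

Step 29
Reactants: 34 oxy-Cope precursor
Product: 37 ten-membered C9 ketone with Z C3=C4, via potassium alkoxide 35 (not isolated), via potassium enolate 36 (not isolated)
Conditions: KH, 18-crown-6, THF, 0 → 40 °C; then AcOH, THF, −78 °C
Reagents that add atoms: none
Why: KH with the crown ether gives the free C9 alkoxide 35, whose oxyanion weakens C4–C9; the 1,5-diene C1=C10–C9–C4–C3=C2 then undergoes a [3,3]-sigmatropic shift that breaks C4–C9, forms C1–C2 and leaves the C9 enolate 36. The closest known reaction is the anionic oxy-Cope ring expansion of cis-1,2-dialkenylcyclohexanols to cyclodec-5-enones. No macrocyclisation is involved: ring C grows from six to ten members as C10, C1, C2 and C3 are inserted between C9 and C4. The silylene holds O6 and O8 axial, which makes ring A axial at C9 and the enol ether equatorial at C4; on the reacting chair the C4–C5 bond is then axial and C9–C8 equatorial, so C3=C4 forms Z, while the chair leading to the E alkene would need the flipped ring C that the bridge forbids. C1 is set because this chair brings C2 onto the face of the tetrasubstituted alkene anti to the C11 methyl, whereas the boat would attack syn to it, so the ring A stereocentres reinforce the chair. C2 is set because the E geometry keeps the enol ether oxygen equatorial, so the C9/C4 configuration is relayed to C1/C2. C10 is set by protonation of 36 at −78 °C anti to the C1 methyl, and since C10 is enolisable the trans-fused ketone can also be reached by base equilibration. The step needs chair over boat, one chair over the other, and an alkoxide that rearranges faster than silicon migrates to it; the bridge, the C11 methyl and the bulk of the di-tert-butylsilylene are the features meant to secure these.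

Step 30
Reactants: 37 C9 ketone
Product: 38 C9 alcohol
Conditions: LiAlH4, THF, −78 → −20 °C
Reagents that add atoms: none
Why: A small hydride is needed for this flanked ketone; Felkin–Anh attack anti to the quaternary C1 at the neighbouring C10 stereocentre should give the C9 configuration of the target, and no other group in 37 is reducible.

Step 31
Reactants: 38 C9 alcohol
Product: 39 C2,C9 diol
Conditions: DDQ, CH2Cl2/pH 7 buffer, 0 °C
Reagents that add atoms: none
Why: Oxidative cleavage of the 4-methoxybenzyl ether frees the allylic C2 hydroxyl; silyl ethers, ketal and acetal are inert.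

Step 32
Reactants: 39 diol
Product: 40 C2,C9 diacetate
Conditions: Ac2O, DMAP, Et3N, CH2Cl2, rt → 40 °C
Reagents that add atoms: acetic anhydride CC(=O)OC(C)=O
Why: Both secondary hydroxyls are acetylated in one operation; every other oxygen is still protected.

Step 33
Reactants: 40 diacetate
Product: 41 C14 alcohol with C19 methyl acetal
Conditions: PPTS, MeOH, rt → 40 °C
Reagents that add atoms: methanol CO
Why: Mild acid methanolysis removes the triethylsilyl ether and exchanges the silyl lactol acetal for the methyl acetal, while the tert-butyldimethylsilyl ether, the silylene and the dioxolane remain.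

Step 34
Reactants: 41 C14 alcohol
Product: 42 C14 butyrate
Conditions: (n-PrCO)2O, DMAP, Et3N, CH2Cl2, 40 °C
Reagents that add atoms: butanoic anhydride CCCC(=O)OC(=O)CCC
Why: The only free hydroxyl is acylated while no ketone is present, so no base-sensitive β-acyloxy ketone exists yet.

Step 35
Reactants: 42 butyrate
Product: 43 C5 enone with C19 lactol
Conditions: PPTS, acetone/H2O (10:1), 45 °C
Reagents that add atoms: water O
Why: Acid hydrolysis unveils the C5 ketone, now conjugated with C3=C4, and the lactol in one step; the silylene and the C12 silyl ether tolerate these conditions.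

Step 36
Reactants: 43 lactol
Product: 44 γ-lactone (C5 enone, O6,O8-silylene)
Conditions: TEMPO (cat.), PhI(OAc)2, CH2Cl2, rt
Reagents that add atoms: none
Why: Non-basic oxoammonium oxidation of the hemiacetal gives the lactone; no other free hydroxyl is present.

Step 37
Reactants: 44 silylene
Product: 45 C6,C8 diol (α-hydroxy enone)
Conditions: HF·pyridine, pyridine, THF, 0 °C
Reagents that add atoms: none
Why: The dialkoxysilane is cleaved by buffered fluoride much faster than the hindered secondary tert-butyldimethylsilyl ether at C12.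

Step 38
Reactants: 45 diol
Product: 47 C6 chloride (α-chloro enone with inverted C6), via triflate 46 (not isolated)
Conditions: Tf2O, pyridine, CH2Cl2, −78 → −30 °C; then n-Bu4NCl, −30 → 0 °C
Reagents that add atoms: tetrabutylammonium chloride CCCC[N+](CCCC)(CCCC)CCCC.[Cl-]
Why: Only the secondary C6 hydroxyl is triflated; SN2 displacement next to the carbonyl is fast and inverts C6, and a single equivalent of chloride at low temperature limits exchange epimerisation.

Step 39
Reactants: 47 α-chloro enone
Product: 48 C5 methylene compound (12-O-silyl precursor of the target)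
Conditions: Cp2Ti(μ-Cl)(μ-CH2)AlMe2 (3 equiv), pyridine (cat.), THF/toluene, −40 → 0 °C
Reagents that add atoms: Tebbe reagent C[Al](C)C[Ti](Cl)(C1C=CC=C1)C1C=CC=C1
Why: Tebbe methylenation is non-basic, so the α-chloro ketone is neither enolised nor substituted, and the single ketone reacts before the esters and the lactone; the excess covers the equivalent taken up by the free C8 hydroxyl, which is returned on aqueous work-up.

Step 40
Reactants: 48 C12 silyl ether
Product: 49 C12 alcohol
Conditions: HF·pyridine, THF, rt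
Reagents that add atoms: none
Why: Acidic fluoride removes the last silyl group without acyl migration or loss of the allylic chloride.

Step 41
Reactants: 49 C12 alcohol
Product: 50 CNP0283653.1
Conditions: Dess–Martin periodinane, NaHCO3, CH2Cl2, 0 °C → rt
Reagents that add atoms: none
Why: Buffered, non-basic oxidation forms the C12 ketone last, so C11 is not epimerised and the β-butyrate is not eliminated.

## Compound list

1 | (R)-carvone | CC(=C)[C@@H]1CC=C(C)C(=O)C1 | starting material
2 | (5R,6S)-2,6-dimethyl-5-(prop-1-en-2-yl)cyclohex-2-en-1-one | CC(=C)[C@@H]1CC=C(C)C(=O)[C@H]1C | intermediate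
3 | 2,3-epoxy ketone of 2, oxirane trans to isopropenyl | CC(=C)[C@@H]1C[C@H]2O[C@@]2(C)C(=O)[C@H]1C | intermediate
4 | (4S,5R)-2,4-dimethyl-5-(prop-1-en-2-yl)cyclohexane-1,3-dione | CC(=C)[C@@H]1CC(=O)C(C)C(=O)[C@H]1C | intermediate
5 | (5R,6S)-3-methoxy-2,6-dimethyl-5-(prop-1-en-2-yl)cyclohex-2-en-1-one | CC(=C)[C@@H]1CC(OC)=C(C)C(=O)[C@H]1C | intermediate
6 | (4S,5R)-3-bromo-2,4-dimethyl-5-(prop-1-en-2-yl)cyclohex-2-en-1-one | CC(=C)[C@@H]1CC(=O)C(C)=C(Br)[C@H]1C | intermediate
7 | (4S,5R)-3-bromo-5-(1-hydroperoxy-1-methoxyethyl)-2,4-dimethylcyclohex-2-en-1-one | COC(C)(OO)[C@@H]1CC(=O)C(C)=C(Br)[C@H]1C | intermediate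
8 | (4S,5R)-5-acetoxy-3-bromo-2,4-dimethylcyclohex-2-en-1-one | CC(=O)O[C@@H]1CC(=O)C(C)=C(Br)[C@H]1C | intermediate
9 | (1S,4S,5R)-5-acetoxy-3-bromo-2,4-dimethylcyclohex-2-en-1-ol | CC(=O)O[C@@H]1C[C@H](O)C(C)=C(Br)[C@H]1C | intermediate
10 | 1-O-triethylsilyl ether of 9 | CC(=O)O[C@@H]1C[C@H](O[Si](CC)(CC)CC)C(C)=C(Br)[C@H]1C | intermediate
11 | ring A C12 alcohol with C14 triethylsilyl ether | O[C@@H]1C[C@H](O[Si](CC)(CC)CC)C(C)=C(Br)[C@H]1C | intermediate
12 | ring A bromide, (1S,4S,5R)-3-bromo-5-(tert-butyldimethylsilyloxy)-2,4-dimethyl-1-(triethylsilyloxy)cyclohex-2-ene | CC(C)(C)[Si](C)(C)O[C@@H]1C[C@H](O[Si](CC)(CC)CC)C(C)=C(Br)[C@H]1C | intermediate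
13 | methyl 4,6-O-benzylidene-α-D-mannopyranoside | CO[C@H]1O[C@@H]2CO[C@@H](c3ccccc3)O[C@H]2[C@H](O)[C@@H]1O | starting material
14 | methyl 4,6-O-benzylidene-3-O-(2-bromopropanoyl)-α-D-mannopyranoside | CO[C@H]1O[C@@H]2CO[C@@H](c3ccccc3)O[C@H]2[C@H](OC(=O)C(C)Br)[C@@H]1O | intermediate
15 | methyl 4,6-O-benzylidene-3-O-(2-bromopropanoyl)-α-D-arabino-hexopyranosid-2-ulose | CO[C@H]1O[C@@H]2CO[C@@H](c3ccccc3)O[C@H]2[C@H](OC(=O)C(C)Br)C1=O | intermediate
16 | diiodosamarium enolate of 15 (trivalent samarium) | CO[C@H]1O[C@@H]2CO[C@@H](c3ccccc3)O[C@H]2[C@H](OC(O[Sm](I)I)=CC)C1=O | intermediate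
17 | methyl 4,6-O-benzylidene-2-C-[(1S)-1-carboxyethyl]-α-D-glucopyranoside 3-lactone (cis-fused, C8 hydroxyl free) | CO[C@H]1O[C@@H]2CO[C@@H](c3ccccc3)O[C@H]2[C@@H]4OC(=O)[C@@H](C)[C@]14O | intermediate
18 | methyl 4-O-benzoyl-6-bromo-6-deoxy analogue of 17 | CO[C@H]1O[C@H](CBr)[C@@H](OC(=O)c2ccccc2)[C@@H]3OC(=O)[C@@H](C)[C@]13O | intermediate
19 | methyl 4-O-benzoyl-6-deoxy-hex-5-enopyranoside analogue of 17 | CO[C@H]1OC(=C)[C@@H](OC(=O)c2ccccc2)[C@@H]3OC(=O)[C@@H](C)[C@]13O | intermediate
20 | ring C cyclohexanone: C5 ketone, C6 benzoate, C7–C8 fused lactone, C8 hydroxyl, C9 carbinol | O[C@H]1CC(=O)[C@@H](OC(=O)c2ccccc2)[C@@H]3OC(=O)[C@@H](C)[C@]13O | intermediate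
21 | C5 ethylene ketal of 20 | O[C@H]1CC2(OCCO2)[C@@H](OC(=O)c4ccccc4)[C@@H]3OC(=O)[C@@H](C)[C@]13O | intermediate
22 | ring C C9 ketone | O=C1CC2(OCCO2)[C@@H](OC(=O)c4ccccc4)[C@@H]3OC(=O)[C@@H](C)[C@]13O | intermediate
23 | ring C C9 enol triflate | FC(F)(F)S(=O)(=O)OC1=CC2(OCCO2)[C@@H](OC(=O)c4ccccc4)[C@@H]3OC(=O)[C@@H](C)[C@]13O | intermediate
24 | ring A vinyllithium | [Li]C1=C(C)[C@@H](O[Si](CC)(CC)CC)C[C@@H](O[Si](C)(C)C(C)(C)C)[C@@H]1C | intermediate
25 | ring A vinylzinc chloride | Cl[Zn]C1=C(C)[C@@H](O[Si](CC)(CC)CC)C[C@@H](O[Si](C)(C)C(C)(C)C)[C@@H]1C | intermediate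
26 | coupled diene (ring A on C9, C9=C4) | C1(C5=C(C)[C@@H](O[Si](CC)(CC)CC)C[C@@H](O[Si](C)(C)C(C)(C)C)[C@@H]5C)=CC2(OCCO2)[C@@H](OC(=O)c4ccccc4)[C@@H]3OC(=O)[C@@H](C)[C@]13O | intermediate
27 | 4,9-epoxide syn to the C8 hydroxyl | [C@@]16(C5=C(C)[C@@H](O[Si](CC)(CC)CC)C[C@@H](O[Si](C)(C)C(C)(C)C)[C@@H]5C)O[C@H]6C2(OCCO2)[C@@H](OC(=O)c4ccccc4)[C@@H]3OC(=O)[C@@H](C)[C@]13O | intermediate
28 | C4 (trimethylsilyl)ethynyl C9 carbinol | O[C@@]1(C5=C(C)[C@@H](O[Si](CC)(CC)CC)C[C@@H](O[Si](C)(C)C(C)(C)C)[C@@H]5C)[C@H](C#C[Si](C)(C)C)C2(OCCO2)[C@@H](OC(=O)c4ccccc4)[C@@H]3OC(=O)[C@@H](C)[C@]13O | intermediate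
29 | C4 ethynyl C6,C8,C9-triol lactone | O[C@@]1(C5=C(C)[C@@H](O[Si](CC)(CC)CC)C[C@@H](O[Si](C)(C)C(C)(C)C)[C@@H]5C)[C@H](C#C)C2(OCCO2)[C@@H](O)[C@@H]3OC(=O)[C@@H](C)[C@]13O | intermediate
30 | O6,O8-di-tert-butylsilylene lactone | O[C@@]1(C6=C(C)[C@@H](O[Si](CC)(CC)CC)C[C@@H](O[Si](C)(C)C(C)(C)C)[C@@H]6C)[C@H](C#C)C2(OCCO2)[C@H]4O[Si](C(C)(C)C)(C(C)(C)C)O[C@@]15[C@H](C)C(=O)O[C@@H]45 | intermediate
31 | C19 lactol | O[C@@]1(C6=C(C)[C@@H](O[Si](CC)(CC)CC)C[C@@H](O[Si](C)(C)C(C)(C)C)[C@@H]6C)[C@H](C#C)C2(OCCO2)[C@H]4O[Si](C(C)(C)C)(C(C)(C)C)O[C@@]15[C@H](C)[C@@H](O)O[C@@H]45 | intermediate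
32 | C19 lactol tert-butyldimethylsilyl acetal | O[C@@]1(C6=C(C)[C@@H](O[Si](CC)(CC)CC)C[C@@H](O[Si](C)(C)C(C)(C)C)[C@@H]6C)[C@H](C#C)C2(OCCO2)[C@H]4O[Si](C(C)(C)C)(C(C)(C)C)O[C@@]15[C@H](C)[C@@H](O[Si](C)(C)C(C)(C)C)O[C@@H]45 | intermediate
33 | (E)-alkenyl pinacol boronate | O[C@@]1(C6=C(C)[C@@H](O[Si](CC)(CC)CC)C[C@@H](O[Si](C)(C)C(C)(C)C)[C@@H]6C)[C@H](/C=C/B7OC(C)(C)C(C)(C)O7)C2(OCCO2)[C@H]4O[Si](C(C)(C)C)(C(C)(C)C)O[C@@]15[C@H](C)[C@@H](O[Si](C)(C)C(C)(C)C)O[C@@H]45 | intermediate
34 | oxy-Cope precursor, cis-dialkenyl ring C carbinol | O[C@@]1(C6=C(C)[C@@H](O[Si](CC)(CC)CC)C[C@@H](O[Si](C)(C)C(C)(C)C)[C@@H]6C)[C@H](/C=C/OCc7ccc(OC)cc7)C2(OCCO2)[C@H]4O[Si](C(C)(C)C)(C(C)(C)C)O[C@@]15[C@H](C)[C@@H](O[Si](C)(C)C(C)(C)C)O[C@@H]45 | intermediate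
35 | potassium C9 alkoxide of 34 | [K+].[O-][C@@]1(C6=C(C)[C@@H](O[Si](CC)(CC)CC)C[C@@H](O[Si](C)(C)C(C)(C)C)[C@@H]6C)[C@H](/C=C/OCc7ccc(OC)cc7)C2(OCCO2)[C@H]4O[Si](C(C)(C)C)(C(C)(C)C)O[C@@]15[C@H](C)[C@@H](O[Si](C)(C)C(C)(C)C)O[C@@H]45 | intermediate
36 | potassium C9 enolate of the ten-membered ring | O1CCOC12/C=C\[C@H](OCc3ccc(OC)cc3)[C@]4(C)/C([C@@H](C)[C@H](O[Si](C)(C)C(C)(C)C)C[C@@H]4O[Si](CC)(CC)CC)=C(\[O-])[C@@]56O[Si](C(C)(C)C)(C(C)(C)C)O[C@H]2[C@@H]6O[C@H](O[Si](C)(C)C(C)(C)C)[C@H]5C.[K+] | intermediate
37 | ten-membered C9 ketone with Z C3=C4 | O1CCOC12/C=C\[C@H](OCc3ccc(OC)cc3)[C@]4(C)[C@H]([C@@H](C)[C@H](O[Si](C)(C)C(C)(C)C)C[C@@H]4O[Si](CC)(CC)CC)C(=O)[C@@]56O[Si](C(C)(C)C)(C(C)(C)C)O[C@H]2[C@@H]6O[C@H](O[Si](C)(C)C(C)(C)C)[C@H]5C | intermediate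
38 | C9 alcohol | O1CCOC12/C=C\[C@H](OCc3ccc(OC)cc3)[C@]4(C)[C@H]([C@@H](C)[C@H](O[Si](C)(C)C(C)(C)C)C[C@@H]4O[Si](CC)(CC)CC)[C@H](O)[C@@]56O[Si](C(C)(C)C)(C(C)(C)C)O[C@H]2[C@@H]6O[C@H](O[Si](C)(C)C(C)(C)C)[C@H]5C | intermediate
39 | C2,C9 diol | O1CCOC12/C=C\[C@H](O)[C@]4(C)[C@H]([C@@H](C)[C@H](O[Si](C)(C)C(C)(C)C)C[C@@H]4O[Si](CC)(CC)CC)[C@H](O)[C@@]56O[Si](C(C)(C)C)(C(C)(C)C)O[C@H]2[C@@H]6O[C@H](O[Si](C)(C)C(C)(C)C)[C@H]5C | intermediate
40 | C2,C9 diacetate | O1CCOC12/C=C\[C@H](OC(C)=O)[C@]4(C)[C@H]([C@@H](C)[C@H](O[Si](C)(C)C(C)(C)C)C[C@@H]4O[Si](CC)(CC)CC)[C@H](OC(C)=O)[C@@]56O[Si](C(C)(C)C)(C(C)(C)C)O[C@H]2[C@@H]6O[C@H](O[Si](C)(C)C(C)(C)C)[C@H]5C | intermediate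
41 | C14 alcohol with C19 methyl acetal | O1CCOC12/C=C\[C@H](OC(C)=O)[C@]4(C)[C@H]([C@@H](C)[C@H](O[Si](C)(C)C(C)(C)C)C[C@@H]4O)[C@H](OC(C)=O)[C@@]56O[Si](C(C)(C)C)(C(C)(C)C)O[C@H]2[C@@H]6O[C@H](OC)[C@H]5C | intermediate
42 | C14 butyrate | O1CCOC12/C=C\[C@H](OC(C)=O)[C@]4(C)[C@H]([C@@H](C)[C@H](O[Si](C)(C)C(C)(C)C)C[C@@H]4OC(=O)CCC)[C@H](OC(C)=O)[C@@]56O[Si](C(C)(C)C)(C(C)(C)C)O[C@H]2[C@@H]6O[C@H](OC)[C@H]5C | intermediate
43 | C5 enone with C19 lactol | O=C2/C=C\[C@H](OC(C)=O)[C@]4(C)[C@H]([C@@H](C)[C@H](O[Si](C)(C)C(C)(C)C)C[C@@H]4OC(=O)CCC)[C@H](OC(C)=O)[C@@]56O[Si](C(C)(C)C)(C(C)(C)C)O[C@H]2[C@@H]6O[C@H](O)[C@H]5C | intermediate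
44 | C5 enone γ-lactone with O6,O8-silylene | O=C2/C=C\[C@H](OC(C)=O)[C@]4(C)[C@H]([C@@H](C)[C@H](O[Si](C)(C)C(C)(C)C)C[C@@H]4OC(=O)CCC)[C@H](OC(C)=O)[C@@]56O[Si](C(C)(C)C)(C(C)(C)C)O[C@H]2[C@@H]6OC(=O)[C@H]5C | intermediate
45 | C6,C8 diol (α-hydroxy enone) | O=C1/C=C\[C@H](OC(C)=O)[C@]2(C)[C@H]([C@@H](C)[C@H](O[Si](C)(C)C(C)(C)C)C[C@@H]2OC(=O)CCC)[C@H](OC(C)=O)[C@@]2(O)[C@H](C)C(=O)O[C@H]2[C@@H]1O | intermediate
46 | C6 triflate | O=C1/C=C\[C@H](OC(C)=O)[C@]2(C)[C@H]([C@@H](C)[C@H](O[Si](C)(C)C(C)(C)C)C[C@@H]2OC(=O)CCC)[C@H](OC(C)=O)[C@@]2(O)[C@H](C)C(=O)O[C@H]2[C@@H]1OS(=O)(=O)C(F)(F)F | intermediate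
47 | C6 chloride (α-chloro enone, C6 inverted) | O=C1/C=C\[C@H](OC(C)=O)[C@]2(C)[C@H]([C@@H](C)[C@H](O[Si](C)(C)C(C)(C)C)C[C@@H]2OC(=O)CCC)[C@H](OC(C)=O)[C@@]2(O)[C@H](C)C(=O)O[C@H]2[C@H]1Cl | intermediate
48 | 12-O-(tert-butyldimethylsilyl) C5 methylene compound | C=C1/C=C\[C@H](OC(C)=O)[C@]2(C)[C@H]([C@@H](C)[C@H](O[Si](C)(C)C(C)(C)C)C[C@@H]2OC(=O)CCC)[C@H](OC(C)=O)[C@@]2(O)[C@H](C)C(=O)O[C@H]2[C@H]1Cl | intermediate
49 | C12 alcohol | C=C1/C=C\[C@H](OC(C)=O)[C@]2(C)[C@H]([C@@H](C)[C@H](O)C[C@@H]2OC(=O)CCC)[C@H](OC(C)=O)[C@@]2(O)[C@H](C)C(=O)O[C@H]2[C@H]1Cl | intermediate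
50 | CNP0283653.1 | C=C1/C=C\[C@H](OC(C)=O)[C@]2(C)[C@H]([C@@H](C)C(=O)C[C@@H]2OC(=O)CCC)[C@H](OC(C)=O)[C@@]2(O)[C@H](C)C(=O)O[C@H]2[C@H]1Cl | target

## Step count and least certain steps

Total step count: 41. Longest linear sequence: 32 steps (steps 1–10 and 20–41, from (R)-carvone 1); the ring C branch from 13 runs 31 steps.

**Step 29 (key step).** The tetrasubstituted C1 terminus may react too slowly, so that the alkoxide instead fragments or silicon migrates from O8 to the C9 oxygen. A boat transition state would misplace C1 and C2, and protonation at C10 may occur syn to the C1 methyl. Fallback: setting out from 34, the C9 hydroxyl is silylated (Me3SiOTf, 2,6-lutidine) to the C9 trimethylsilyl ether of 34 F1. Heating F1 in o-dichlorobenzene at about 190 °C effects the neutral silyloxy-Cope shift through the same locked chair and gives the ten-membered C9 trimethylsilyl enol ether F2. Mild methanolysis (K2CO3, MeOH) with protonation at C10 returns to the route at 37. No alkoxide is present, so silyl migration and anionic fragmentation are removed.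

**Step 22.** The Lewis-acidic alane may ionise the tertiary, allylic C9–O bond, leading to rearrangement or attack at C9, while SN2 at C4 is slowed by the neighbouring ketal. Fallback: setting out from 27, the epoxide is opened with vinylmagnesium bromide and catalytic CuI, a softer and non-ionising organocopper SN2, to the C4 vinyl carbinol F3. Steps 23–26 are run on the vinyl series: K2CO3/MeOH gives the vinyl triol F4, t-Bu2Si(OTf)2 the vinyl silylene lactone F5, i-Bu2AlH the vinyl lactol F6, and t-BuMe2SiCl the vinyl lactol silyl acetal F7. Cross-metathesis of F7 with vinylboronic acid pinacol ester (second-generation Grubbs catalyst) returns to the route at 33.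

**Step 20.** Transmetalation of the hindered tetrasubstituted alkenylzinc may be slow, so that protonation by the free C8 hydroxyl or homocoupling takes over. Fallback: setting out from 12 and ketone 22, vinyllithium 24 is transmetalated with CeCl3 and added to the C9 ketone to give the C9 tertiary carbinol F8, whose C9 configuration does not matter. Dehydration with the Burgess reagent, possible only toward C4, returns to the route at 26.

**Step 30.** Hydride may approach the C9 carbonyl from the face set by the C8 substituents instead of the Felkin face at C10 and give the C9 epimer. Fallback: setting out from 37 again, the reduction is run under thermodynamic control by reversible hydride transfer (Al(Oi-Pr)3, 2-propanol, Meerwein–Ponndorf–Verley), which selects the more stable carbinol, not the kinetic one, and returns at 38; no new compound is involved.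

**Step 39.** The titanium carbenoid may dehalogenate or enolise the α-chloro ketone, or attack the lactone, and the chlorodimethylaluminium that is released may ionise the newly formed allylic chloride. Fallback: the order is changed. Setting out from 44, the C5 ketone is methylenated before any chloride is present (Ph3P=CH2, THF) to the C5 methylene silylene lactone F9. HF·pyridine then frees the C5-methylene C6,C8 diol F10, and the allylic C6 alcohol is converted into the chloride with inversion (N-chlorosuccinimide, Me2S, Corey–Kim conditions), returning at 48.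

**Step 4.** Etherification may be poorly regioselective, so that part of the material ends with bromine on C14 after step 5. Fallback: regiochemistry is fixed from the enone instead. Setting out from 2, conjugate addition of thiophenol (Et3N) gives the 3-phenylthio ketone F11. Chlorination with N-chlorosuccinimide and loss of HCl gives the 3-phenylthio enone F12, whose carbonyl can only be C10. The same oxalyl bromide transposition with hydrolytic work-up returns at 6.

## Further compounds

F1 | step 29 | C9 trimethylsilyl ether of 34 | C[Si](C)(C)O[C@@]1(C6=C(C)[C@@H](O[Si](CC)(CC)CC)C[C@@H](O[Si](C)(C)C(C)(C)C)[C@@H]6C)[C@H](/C=C/OCc7ccc(OC)cc7)C2(OCCO2)[C@H]4O[Si](C(C)(C)C)(C(C)(C)C)O[C@@]15[C@H](C)[C@@H](O[Si](C)(C)C(C)(C)C)O[C@@H]45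
F2 | step 29 | ten-membered C9 trimethylsilyl enol ether | O1CCOC12/C=C\[C@H](OCc3ccc(OC)cc3)[C@]4(C)/C([C@@H](C)[C@H](O[Si](C)(C)C(C)(C)C)C[C@@H]4O[Si](CC)(CC)CC)=C(\O[Si](C)(C)C)[C@@]56O[Si](C(C)(C)C)(C(C)(C)C)O[C@H]2[C@@H]6O[C@H](O[Si](C)(C)C(C)(C)C)[C@H]5C
F3 | step 22 | C4 vinyl carbinol | O[C@@]1(C5=C(C)[C@@H](O[Si](CC)(CC)CC)C[C@@H](O[Si](C)(C)C(C)(C)C)[C@@H]5C)[C@H](C=C)C2(OCCO2)[C@@H](OC(=O)c4ccccc4)[C@@H]3OC(=O)[C@@H](C)[C@]13O
F4 | step 22 | vinyl triol | O[C@@]1(C5=C(C)[C@@H](O[Si](CC)(CC)CC)C[C@@H](O[Si](C)(C)C(C)(C)C)[C@@H]5C)[C@H](C=C)C2(OCCO2)[C@@H](O)[C@@H]3OC(=O)[C@@H](C)[C@]13O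
F5 | step 22 | vinyl silylene lactone | O[C@@]1(C6=C(C)[C@@H](O[Si](CC)(CC)CC)C[C@@H](O[Si](C)(C)C(C)(C)C)[C@@H]6C)[C@H](C=C)C2(OCCO2)[C@H]4O[Si](C(C)(C)C)(C(C)(C)C)O[C@@]15[C@H](C)C(=O)O[C@@H]45
F6 | step 22 | vinyl lactol | O[C@@]1(C6=C(C)[C@@H](O[Si](CC)(CC)CC)C[C@@H](O[Si](C)(C)C(C)(C)C)[C@@H]6C)[C@H](C=C)C2(OCCO2)[C@H]4O[Si](C(C)(C)C)(C(C)(C)C)O[C@@]15[C@H](C)[C@@H](O)O[C@@H]45
F7 | step 22 | vinyl lactol silyl acetal | O[C@@]1(C6=C(C)[C@@H](O[Si](CC)(CC)CC)C[C@@H](O[Si](C)(C)C(C)(C)C)[C@@H]6C)[C@H](C=C)C2(OCCO2)[C@H]4O[Si](C(C)(C)C)(C(C)(C)C)O[C@@]15[C@H](C)[C@@H](O[Si](C)(C)C(C)(C)C)O[C@@H]45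
F8 | step 20 | C9 tertiary carbinol | OC1(C5=C(C)[C@@H](O[Si](CC)(CC)CC)C[C@@H](O[Si](C)(C)C(C)(C)C)[C@@H]5C)CC2(OCCO2)[C@@H](OC(=O)c4ccccc4)[C@@H]3OC(=O)[C@@H](C)[C@]13O
F0 | step 30 | none | none
F9 | step 39 | C5 methylene silylene lactone | C=C2/C=C\[C@H](OC(C)=O)[C@]4(C)[C@H]([C@@H](C)[C@H](O[Si](C)(C)C(C)(C)C)C[C@@H]4OC(=O)CCC)[C@H](OC(C)=O)[C@@]56O[Si](C(C)(C)C)(C(C)(C)C)O[C@H]2[C@@H]6OC(=O)[C@H]5C
F10 | step 39 | C5-methylene C6,C8 diol | C=C1/C=C\[C@H](OC(C)=O)[C@]2(C)[C@H]([C@@H](C)[C@H](O[Si](C)(C)C(C)(C)C)C[C@@H]2OC(=O)CCC)[C@H](OC(C)=O)[C@@]2(O)[C@H](C)C(=O)O[C@H]2[C@@H]1O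
F11 | step 4 | 3-phenylthio ketone | CC(=C)[C@@H]1CC(Sc2ccccc2)C(C)C(=O)[C@H]1C
F12 | step 4 | 3-phenylthio enone | CC(=C)[C@@H]1CC(Sc2ccccc2)=C(C)C(=O)[C@H]1C
A1 | alternative 1 | 9-O-triethylsilyl-9-deacetyl target | C=C1/C=C\[C@H](OC(C)=O)[C@]2(C)[C@H]([C@@H](C)C(=O)C[C@@H]2OC(=O)CCC)[C@H](O[Si](CC)(CC)CC)[C@@]2(O)[C@H](C)C(=O)O[C@H]2[C@H]1Cl
A2 | alternative 1 | C8 ketone C7 2-bromopropanoate | C=C1/C=C\[C@H](OC(C)=O)[C@]2(C)[C@H]([C@@H](C)C(=O)C[C@@H]2OC(=O)CCC)[C@H](O[Si](CC)(CC)CC)C(=O)[C@@H](OC(=O)C(C)Br)[C@H]1Cl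
A3 | alternative 2 | ten-membered 2,7-dione | O1CCOC12CCC(=O)[C@]3(C)[C@H]([C@@H](C)[C@@H](O[Si](CC)(CC)CC)C[C@@H]3OC(=O)CCC)[C@H](OC(C)=O)[C@@](O)([C@H](C)C(=O)OC)C(=O)[C@H]2Cl
A4 | alternative 2 | octalin with C2=C7 ring-fusion alkene | O1CCOC12CCC=4[C@]3(C)[C@H]([C@@H](C)[C@@H](O[Si](CC)(CC)CC)C[C@@H]3OC(=O)CCC)[C@H](OC(C)=O)[C@@](O)([C@H](C)C(=O)OC)C4[C@H]2Cl
A5 | alternative 3 | ten-membered C9 hydroxy C8 ketone | C=C1/C=C\[C@H](O[Si](C)(C)C(C)(C)C)[C@]2(C)[C@H](C(C)=CC[C@@H]2O[Si](C(C)C)(C(C)C)C(C)C)[C@H](O)C(=O)[C@@H](O[Si](CC)(CC)CC)[C@H]1Cl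
A6 | alternative 3 | 13-membered α-allyloxy ketone | C=C1/C=C\[C@H](O[Si](C)(C)C(C)(C)C)[C@]2(C)C=C(C)[C@@H](OCC(=O)[C@@H](O[Si](CC)(CC)CC)[C@H]1Cl)C[C@@H]2O[Si](C(C)C)(C(C)C)C(C)C
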